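## Retrosynthetic overview

1. The spiro-dihydropyran is cut last, by an inverse-demand oxa-Diels–Alder reaction, into alantolactone (exocyclic C11=C13 as dienophile) and the 2-substituted acrolein of the carbocyclic half.
2. In the lactone half, C13 comes from α-methylenation, and the C8–O bond from Baeyer–Villiger oxidation of a cyclobutanone whose C12–C8 bond is temporary.
3. Key disconnection: ring B and the cyclobutanone come from one intramolecular [2+2] of a keteniminium (C8=C12) with the terminal double bond (C7=C11) of a (Z)-diene on ring A, forming C12–C11 and C8–C7. The feature that allows this is the C7–C8 edge shared by cyclohexene ring B and the γ-lactone, with the C5=C6 double bond next to C7 and C12 one oxygen insertion away from the carbinol C8.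
4. The (Z)-diene comes from a bicyclic enone: Baeyer–Villiger oxidation gives a seven-membered enol lactone (a temporary ring that fixes the geometry), which is opened by a chiral lithium amide, triflated and vinylated.
5. Ring order: ring A (bought) → temporary enone ring → temporary enol-lactone ring → ring B plus cyclobutane (key step) → γ-lactone → dihydropyran; the cyclohexane of the other half comes from (S)-carvone.

Key step: step 8

Remark on the chemistry: atoms of the lactone half are numbered as in eudesmane (methyls on C4 and C10, C5=C6, lactone fusion C7/C8, spiro C11, carbonyl C12, pyran CH2 C13). The SMILES is read as alantolactone configuration in that half and the configuration enantiomeric to natural β-elemene in the other half.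

## Route

Step 1
Reactants: 1 2-methylcyclohexanone; 2 (S)-1-phenylethylamine; 3 but-3-en-2-one
Product: 6 (R)-2-methyl-2-(3-oxobutyl)cyclohexan-1-one, via imine 4 (not isolated), via keto imine 5 (not isolated)
Conditions: 2, TsOH (cat.), PhMe, reflux, −H2O; then 3, neat, 40 °C; then 10% aq. AcOH, rt
Reagents that add atoms: water, O
Why: Chiral-imine Michael addition (aza-ene type): the more substituted secondary enamine tautomer of 4 adds to the enone through a cyclic transition state on the face away from the phenyl group of the (S)-auxiliary, which sets the quaternary centre as R, and mild acid hydrolysis frees the 1,5-diketone.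

Step 2
Reactants: 6 (R)-2-methyl-2-(3-oxobutyl)cyclohexan-1-one
Product: 7 (R)-4a-methyl-4,4a,5,6,7,8-hexahydronaphthalen-2(3H)-one
Conditions: NaOMe (cat.), MeOH, 60 °C
Reagents that add atoms: none
Why: Intramolecular aldol condensation (second stage of a Robinson annulation) should close the cyclohexenone; the quaternary centre is not enolisable and stays R.

Step 3
Reactants: 7 (R)-4a-methyl-4,4a,5,6,7,8-hexahydronaphthalen-2(3H)-one
Product: 8 (R)-4a-methyl-8-methylidene-4,4a,5,6,7,8-hexahydronaphthalen-2(3H)-one
Conditions: CH2(OEt)2, POCl3, NaOAc, CHCl3, reflux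
Reagents that add atoms: diethoxymethane, CCOCOCC
Why: γ-Methylenation of a fused cyclohex-2-enone: the dienol ether formed in situ is alkoxymethylated at the γ-carbon (vinylogous Mannich/Prins-type reaction) and loses ethanol, as in the 6-methylenation of 3-oxo-4-ene steroids; no stereocentre is made.

Step 4
Reactants: 8 (R)-4a-methyl-8-methylidene-4,4a,5,6,7,8-hexahydronaphthalen-2(3H)-one
Product: 9 (4aR,8S)-4a,8-dimethyl-4,4a,5,6,7,8-hexahydronaphthalen-2(3H)-one
Conditions: H2 (1 atm), RhCl(PPh3)3 (cat.), PhH, rt
Reagents that add atoms: none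
Why: Homogeneous hydrogenation should reduce only the unhindered 1,1-disubstituted exocyclic alkene; H2 is delivered from the face opposite the axial angular methyl, so the new methyl comes out cis to it (8S), and the neutral conditions keep this kinetic, axial epimer.

Step 5
Reactants: 9 (4aR,8S)-4a,8-dimethyl-4,4a,5,6,7,8-hexahydronaphthalen-2(3H)-one
Product: 10 (5aR,9S)-5a,9-dimethyl-5,5a,6,7,8,9-hexahydro-2-benzoxepin-3(4H)-one
Conditions: mCPBA (1.05 equiv), CH2Cl2, 0 °C to rt, dark
Reagents that add atoms: 3-chloroperoxybenzoic acid, O=C(OO)c1cccc(Cl)c1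
Why: Baeyer–Villiger oxidation of a conjugated cyclohexenone in which the alkenyl carbon migrates in preference to the primary alkyl carbon, as in the known conversion of fused enones into seven-membered enol lactones; the ring forces the enol oxygen and C10 onto the same side of the C5=C6 bond.

Step 6
Reactants: 10 (5aR,9S)-5a,9-dimethyl-5,5a,6,7,8,9-hexahydro-2-benzoxepin-3(4H)-one; 11 trans-2,5-dimethylpyrrolidine (the enantiomer that gives the required C8 configuration in step 8)
Product: 13 (Z)-{(2R,6S)-2-[3-(trans-2,5-dimethylpyrrolidin-1-yl)-3-oxopropyl]-2,6-dimethylcyclohexylidene}methyl trifluoromethanesulfonate, via lithium enolate 12 (not isolated)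
Conditions: 11, n-BuLi, THF, −78 °C; then 10, −78 to −30 °C; then PhNTf2, −78 °C to rt
Reagents that add atoms: N-phenylbis(trifluoromethanesulfonimide), O=S(=O)(N(c1ccccc1)S(=O)(=O)C(F)(F)F)C(F)(F)F
Why: Acyl substitution on the enol ester by the lithium amide installs the chiral tertiary amide and frees the aldehyde lithium enolate, whose oxygen is cis to C10 by its ring origin; O-sulfonylation of this configurationally fixed enolate (enolate triflation) keeps the Z geometry.

Step 7
Reactants: 13 (Z)-{(2R,6S)-2-[3-(trans-2,5-dimethylpyrrolidin-1-yl)-3-oxopropyl]-2,6-dimethylcyclohexylidene}methyl trifluoromethanesulfonate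
Product: 14 3-[(1R,2Z,3S)-1,3-dimethyl-2-(prop-2-en-1-ylidene)cyclohexyl]-1-(trans-2,5-dimethylpyrrolidin-1-yl)propan-1-one
Conditions: tributyl(vinyl)stannane, Pd(PPh3)4 (cat.), LiCl, THF, 65 °C
Reagents that add atoms: tributyl(vinyl)stannane, C=C[Sn](CCCC)(CCCC)CCCC
Why: Stille cross-coupling of an alkenyl triflate with a vinylstannane runs with retention of double-bond geometry and should give the (Z)-diene.

Step 8
Reactants: 14 3-[(1R,2Z,3S)-1,3-dimethyl-2-(prop-2-en-1-ylidene)cyclohexyl]-1-(trans-2,5-dimethylpyrrolidin-1-yl)propan-1-one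
Product: 17 tricyclic cyclobutanone (ring B cis-fused to a four-membered ketone C7–C11H2–C12(=O)–C8; 4S,7S,8R,10R), via keteniminium triflate 15 (not isolated), via cyclobutaniminium triflate 16 (not isolated)
Conditions: Tf2O, 2,4,6-collidine, ClCH2CH2Cl, −20 °C to reflux; then H2O, rt
Reagents that add atoms: water, O
Why: O-triflation of the amide and loss of the C8 proton give keteniminium 15; its central carbon C12 bonds to the unsubstituted diene terminus C11 while positive charge spreads over C7 and C5, and C8 then closes on C7, an asynchronous thermal [2+2] that gives iminium 16 and, with water, the ketone. The closest known reactions are the intramolecular keteniminium–alkene [2+2] cycloadditions of ω-alkenyl amides, including those of 2,5-dimethylpyrrolidine amides, and the [2+2] addition of ketenes to 1,3-dienes, which has the same regiochemistry. Ring B closes in the 6-exo mode (C8 onto C7 through the tether C9–C10–C5=C6, held in place by the Z double bond) and the four-membered ring closes by the C12–C11 bond on the same face of C7=C11, so the two rings are cis-fused. C7 and C8 are the new stereocentres: their cis relation follows from the ring fusion, and the face (syn to the C10 methyl, giving 8R and 7S) is meant to be set by the C2-symmetric pyrrolidinium, whose methyl group on the side of the approaching alkene blocks one face of the C8=C12 bond. The step needs site selectivity for the terminal C7=C11 bond over the hindered C5=C6 bond and [2+2] over [4+2], which the free CH2 terminus, the stabilised allyl cation and the six-membered closure should secure, and it needs facial selectivity, for which ring A alone gives no reliable bias and the auxiliary is relied on.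

Step 9
Reactants: 17 tricyclic cyclobutanone
Product: 18 (3aS,5S,8aR,9aR)-5,8a-dimethyl-3a,5,6,7,8,8a,9,9a-octahydronaphtho[2,3-b]furan-2(3H)-one
Conditions: 30% H2O2, AcOH/H2O, 0 °C
Reagents that add atoms: hydrogen peroxide, OO
Why: Baeyer–Villiger ring expansion of the strained cyclobutanone with migration of the more substituted α-carbon C8 (retention) gives the cis-fused γ-lactone with oxygen on C8, as in the classical bicyclic cyclobutanone-to-lactone conversions; dilute H2O2 in AcOH at 0 °C should spare the hindered trisubstituted alkene.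

Step 10
Reactants: 18 (3aS,5S,8aR,9aR)-5,8a-dimethyl-3a,5,6,7,8,8a,9,9a-octahydronaphtho[2,3-b]furan-2(3H)-one
Product: 20 3-[(dimethylamino)methyl] derivative of lactone 18 (C3 epimers), via lithium enolate 19 (not isolated)
Conditions: LiN(iPr)2, THF, −78 °C; then dimethyl(methylidene)ammonium iodide, −78 °C to rt
Reagents that add atoms: dimethyl(methylidene)ammonium iodide, C[N+](C)=C.[I-]
Why: Mannich reaction of the lactone lithium enolate with a preformed iminium salt at C11, the only enolisable position; the C11 centre formed here is destroyed in the next step.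

Step 11
Reactants: 20 3-[(dimethylamino)methyl] derivative of lactone 18
Product: 22 alantolactone, (3aR,5S,8aR,9aR)-5,8a-dimethyl-3-methylidene-3a,5,6,7,8,8a,9,9a-octahydronaphtho[2,3-b]furan-2(3H)-one, via methiodide 21 (not isolated)
Conditions: MeI, MeOH, rt; then NaHCO3, H2O/EtOAc, rt
Reagents that add atoms: none
Why: Quaternisation of the amine followed by base-induced β-elimination (Hofmann-type, E1cB) is the standard route to α-methylene-γ-lactones and should give alantolactone without touching C7 or C8.

Step 12
Reactants: 23 (S)-carvone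
Product: 24 (5S)-2-methyl-5-(prop-1-en-2-yl)cyclohexan-1-one (C2 epimers)
Conditions: LiBH(s-Bu)3 (1.05 equiv), THF, −78 °C; then H2O
Reagents that add atoms: none
Why: Conjugate (1,4) hydride reduction of the enone by the bulky borohydride and protonation of the enolate; C5 is untouched and the C2 mixture does not matter because this centre is re-formed in the next step.

Step 13
Reactants: 24 (5S)-2-methyl-5-(prop-1-en-2-yl)cyclohexan-1-one; 2 (S)-1-phenylethylamine; 25 methyl prop-2-enoate
Product: 28 methyl 3-[(1R,4S)-1-methyl-2-oxo-4-(prop-1-en-2-yl)cyclohexyl]propanoate, via imine 26 (not isolated), via ester imine 27 (not isolated)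
Conditions: 2, TsOH (cat.), PhMe, reflux, −H2O; then 25, THF, 60 °C; then 10% aq. AcOH, rt
Reagents that add atoms: water, O
Why: Chiral-imine Michael addition to an acrylate: the (S)-auxiliary directs the acceptor to the enamine face that places the new chain trans to the isopropenyl group and leaves the methyl group cis to it (reagent control, as used in the eudesmane series), giving the R quaternary centre.

Step 14
Reactants: 28 methyl 3-[(1R,4S)-1-methyl-2-oxo-4-(prop-1-en-2-yl)cyclohexyl]propanoate
Product: 29 3-[(1R,4S)-1-methyl-2-oxo-4-(prop-1-en-2-yl)cyclohexyl]propanoic acid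
Conditions: LiOH, THF/H2O, rt; then 1 M HCl
Reagents that add atoms: lithium hydroxide, [Li+].[OH-]
Why: Ester saponification; no stereocentre is at risk under these conditions.

Step 15
Reactants: 29 3-[(1R,4S)-1-methyl-2-oxo-4-(prop-1-en-2-yl)cyclohexyl]propanoic acid
Product: 30 (2R,5S)-2-ethenyl-2-methyl-5-(prop-1-en-2-yl)cyclohexan-1-one
Conditions: Pb(OAc)4, Cu(OAc)2 (cat.), pyridine, PhH, 80 °C
Reagents that add atoms: none
Why: Oxidative decarboxylation: the primary alkyl radical left after loss of CO2 is oxidised by the copper salt to the terminal alkene, which turns the propanoic acid chain into the vinyl group on the quaternary carbon.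

Step 16
Reactants: 30 (2R,5S)-2-ethenyl-2-methyl-5-(prop-1-en-2-yl)cyclohexan-1-one
Product: 32 1-[(2R,5S)-2-ethenyl-1-hydroxy-2-methyl-5-(prop-1-en-2-yl)cyclohexyl]ethan-1-one (C1 epimers), via enol ether 31 (not isolated)
Conditions: ethyl vinyl ether, t-BuLi, THF, −78 to 0 °C; then CeCl3, 30, THF, −78 °C; then 1 M HCl, rt
Reagents that add atoms: ethyl vinyl ether, C=COCC; water, O
Why: 1,2-Addition of 1-ethoxyvinyllithium (an acetyl anion equivalent; CeCl3 suppresses enolisation of the hindered ketone) and acid hydrolysis of the enol ether give the α-hydroxy methyl ketone; the carbinol configuration does not matter because it is removed in the next step.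

Step 17
Reactants: 32 1-[(2R,5S)-2-ethenyl-1-hydroxy-2-methyl-5-(prop-1-en-2-yl)cyclohexyl]ethan-1-one
Product: 33 1-[(1S,2R,5S)-2-ethenyl-2-methyl-5-(prop-1-en-2-yl)cyclohexyl]ethan-1-one
Conditions: SmI2 (2.5 equiv), THF/MeOH, −78 °C; then K2CO3 (cat.), MeOH, rt
Reagents that add atoms: none
Why: Reductive cleavage of the α-hydroxy ketone C–O bond by SmI2 (ketyl, β-elimination, enolate protonation) followed by base equilibration should place the acetyl group equatorial, cis to the isopropenyl-bearing carbon and trans to the vinyl group (thermodynamic control of the 1S centre).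

Step 18
Reactants: 33 1-[(1S,2R,5S)-2-ethenyl-2-methyl-5-(prop-1-en-2-yl)cyclohexyl]ethan-1-one
Product: 35 2-[(1S,3S,4R)-3-acetyl-4-ethenyl-4-methylcyclohexyl]prop-2-enal, via allylic alcohol 34 (not isolated)
Conditions: SeO2 (cat.), t-BuOOH, CH2Cl2, rt; then MnO2, CH2Cl2, rt
Reagents that add atoms: tert-butyl hydroperoxide, CC(C)(C)OO
Why: Allylic oxidation with SeO2/t-BuOOH (ene reaction then [2,3]-shift) attacks the methyl group of the isopropenyl unit, the only alkene with allylic hydrogens on a CH3 group (the vinyl group has none), and MnO2 oxidises the allylic alcohol to the 2-substituted acrolein.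

Step 19
Reactants: 22 alantolactone; 35 2-[(1S,3S,4R)-3-acetyl-4-ethenyl-4-methylcyclohexyl]prop-2-enal
Product: 36 spiro-dihydropyran adduct (the target skeleton with an acetyl group in place of the ring isopropenyl group)
Conditions: 35 (1.5 equiv), 2,6-di-tert-butyl-4-methylphenol (cat.), PhMe, sealed tube, 120 °C
Reagents that add atoms: none
Why: Inverse-electron-demand oxa-Diels–Alder reaction with the enal as heterodiene and the exocyclic C11=C13 bond as dienophile, with the head-to-head regiochemistry of the acrolein and methacrolein dimerisations (O to C11, CH2 to CH2); the heterodiene should add to the convex face of the cis-fused lactone, the side of H7 and H8 away from ring B, which sets the spiro centre C11.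

Step 20
Reactants: 36 spiro-dihydropyran adduct
Product: 37 CNP0175206.1 (target)
Conditions: Ph3PCH3Br, KN(SiMe3)2, THF, 0 °C; then 36, 0 °C to rt
Reagents that add atoms: methyltriphenylphosphonium bromide, C[P+](c1ccccc1)(c1ccccc1)c1ccccc1.[Br-]
Why: Wittig methylenation of the methyl ketone with the non-stabilised ylide; the lactone and the enol ether should be inert to the ylide at this temperature and the adjacent centre is already in its stable equatorial configuration.

## Compound list

1 | 2-methylcyclohexanone (racemic) | CC1CCCCC1=O | starting material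
2 | (S)-1-phenylethylamine | C[C@H](N)c1ccccc1 | starting material
3 | but-3-en-2-one | C=CC(C)=O | starting material
4 | N-[(S)-1-phenylethyl]imine of 2-methylcyclohexanone | CC1CCCCC1=N[C@@H](C)c1ccccc1 | intermediate (not isolated)
5 | N-[(S)-1-phenylethyl]imine of (R)-2-methyl-2-(3-oxobutyl)cyclohexanone | CC(=O)CC[C@@]1(C)CCCCC1=N[C@@H](C)c1ccccc1 | intermediate (not isolated)
6 | (R)-2-methyl-2-(3-oxobutyl)cyclohexan-1-one | CC(=O)CC[C@@]1(C)CCCCC1=O | intermediate
7 | (R)-4a-methyl-4,4a,5,6,7,8-hexahydronaphthalen-2(3H)-one | O=C1CC[C@@]2(C)CCCCC2=C1 | intermediate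
8 | (R)-4a-methyl-8-methylidene-4,4a,5,6,7,8-hexahydronaphthalen-2(3H)-one | O=C1CC[C@@]2(C)CCCC(=C)C2=C1 | intermediate
9 | (4aR,8S)-4a,8-dimethyl-4,4a,5,6,7,8-hexahydronaphthalen-2(3H)-one | O=C1CC[C@@]2(C)CCC[C@H](C)C2=C1 | intermediate
10 | (5aR,9S)-5a,9-dimethyl-5,5a,6,7,8,9-hexahydro-2-benzoxepin-3(4H)-one (seven-membered enol lactone) | O=C1CC[C@@]2(C)CCC[C@H](C)C2=CO1 | intermediate
11 | trans-2,5-dimethylpyrrolidine (one enantiomer; the SMILES omit its stereocentres here and in 12–16, F1 and F8) | CC1CCC(C)N1 | starting material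
12 | lithium (Z)-enolate of the ring-opened aldehyde amide | [Li]O/C=C1/[C@@H](C)CCC[C@]1(C)CCC(=O)N1C(C)CCC1C | intermediate (not isolated)
13 | (Z)-{(2R,6S)-2-[3-(trans-2,5-dimethylpyrrolidin-1-yl)-3-oxopropyl]-2,6-dimethylcyclohexylidene}methyl trifluoromethanesulfonate | FC(F)(F)S(=O)(=O)O/C=C1/[C@@H](C)CCC[C@]1(C)CCC(=O)N1C(C)CCC1C | intermediate
14 | 3-[(1R,2Z,3S)-1,3-dimethyl-2-(prop-2-en-1-ylidene)cyclohexyl]-1-(trans-2,5-dimethylpyrrolidin-1-yl)propan-1-one | C=C/C=C1/[C@@H](C)CCC[C@]1(C)CCC(=O)N1C(C)CCC1C | intermediate
15 | keteniminium triflate of 14 | C=C/C=C1/[C@@H](C)CCC[C@]1(C)CC=C=[N+]1C(C)CCC1C.[O-]S(=O)(=O)C(F)(F)F | intermediate (not isolated)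
16 | cyclobutaniminium triflate (tricyclic) | C1C(=[N+]2C(C)CCC2C)[C@@H]2C[C@@]3(C)CCC[C@H](C)C3=C[C@@H]21.[O-]S(=O)(=O)C(F)(F)F | intermediate (not isolated)
17 | tricyclic cyclobutanone (C7–C11H2–C12(=O)–C8 ring cis-fused to ring B; 4S,7S,8R,10R) | C1C(=O)[C@@H]2C[C@@]3(C)CCC[C@H](C)C3=C[C@@H]21 | intermediate
18 | (3aS,5S,8aR,9aR)-5,8a-dimethyl-3a,5,6,7,8,8a,9,9a-octahydronaphtho[2,3-b]furan-2(3H)-one | C1C(=O)O[C@@H]2C[C@@]3(C)CCC[C@H](C)C3=C[C@@H]21 | intermediate
19 | lithium enolate of lactone 18 | C1=C(O[Li])O[C@@H]2C[C@@]3(C)CCC[C@H](C)C3=C[C@@H]21 | intermediate (not isolated)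
20 | 3-[(dimethylamino)methyl] derivative of lactone 18 (C3 epimers) | CN(C)CC1C(=O)O[C@@H]2C[C@@]3(C)CCC[C@H](C)C3=C[C@@H]21 | intermediate
21 | trimethylammonium iodide of 20 | C[N+](C)(C)CC1C(=O)O[C@@H]2C[C@@]3(C)CCC[C@H](C)C3=C[C@@H]21.[I-] | intermediate (not isolated)
22 | alantolactone, (3aR,5S,8aR,9aR)-5,8a-dimethyl-3-methylidene-3a,5,6,7,8,8a,9,9a-octahydronaphtho[2,3-b]furan-2(3H)-one | C=C1C(=O)O[C@@H]2C[C@@]3(C)CCC[C@H](C)C3=C[C@@H]21 | intermediate
23 | (S)-carvone, (5S)-2-methyl-5-(prop-1-en-2-yl)cyclohex-2-en-1-one | CC1=CC[C@H](C(=C)C)CC1=O | starting material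
24 | (5S)-2-methyl-5-(prop-1-en-2-yl)cyclohexan-1-one (C2 epimers) | CC1CC[C@H](C(=C)C)CC1=O | intermediate
25 | methyl prop-2-enoate | C=CC(=O)OC | starting material
26 | N-[(S)-1-phenylethyl]imine of 24 | CC1CC[C@H](C(=C)C)CC1=N[C@@H](C)c1ccccc1 | intermediate (not isolated)
27 | N-[(S)-1-phenylethyl]imine of keto ester 28 | COC(=O)CC[C@@]1(C)CC[C@H](C(=C)C)CC1=N[C@@H](C)c1ccccc1 | intermediate (not isolated)
28 | methyl 3-[(1R,4S)-1-methyl-2-oxo-4-(prop-1-en-2-yl)cyclohexyl]propanoate | COC(=O)CC[C@@]1(C)CC[C@H](C(=C)C)CC1=O | intermediate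
29 | 3-[(1R,4S)-1-methyl-2-oxo-4-(prop-1-en-2-yl)cyclohexyl]propanoic acid | OC(=O)CC[C@@]1(C)CC[C@H](C(=C)C)CC1=O | intermediate
30 | (2R,5S)-2-ethenyl-2-methyl-5-(prop-1-en-2-yl)cyclohexan-1-one | C=C[C@@]1(C)CC[C@H](C(=C)C)CC1=O | intermediate
31 | (2R,5S)-2-ethenyl-1-(1-ethoxyethenyl)-2-methyl-5-(prop-1-en-2-yl)cyclohexan-1-ol (C1 epimers) | C=C[C@@]1(C)CC[C@H](C(=C)C)CC1(O)C(=C)OCC | intermediate (not isolated)
32 | 1-[(2R,5S)-2-ethenyl-1-hydroxy-2-methyl-5-(prop-1-en-2-yl)cyclohexyl]ethan-1-one (C1 epimers) | C=C[C@@]1(C)CC[C@H](C(=C)C)CC1(O)C(C)=O | intermediate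
33 | 1-[(1S,2R,5S)-2-ethenyl-2-methyl-5-(prop-1-en-2-yl)cyclohexyl]ethan-1-one | C=C[C@@]1(C)CC[C@H](C(=C)C)C[C@@H]1C(C)=O | intermediate
34 | 1-[(1S,2R,5S)-2-ethenyl-5-(3-hydroxyprop-1-en-2-yl)-2-methylcyclohexyl]ethan-1-one | C=C[C@@]1(C)CC[C@H](C(=C)CO)C[C@@H]1C(C)=O | intermediate (not isolated)
35 | 2-[(1S,3S,4R)-3-acetyl-4-ethenyl-4-methylcyclohexyl]prop-2-enal | C=C[C@@]1(C)CC[C@H](C(=C)C=O)C[C@@H]1C(C)=O | intermediate
36 | spiro-dihydropyran adduct (target skeleton with acetyl in place of the ring isopropenyl group) | C=C[C@@]1(C)CC[C@H](C2=CO[C@@]3(CC2)C(=O)O[C@@H]2C[C@@]4(C)CCC[C@H](C)C4=C[C@@H]23)C[C@@H]1C(C)=O | intermediate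
37 | CNP0175206.1 | C=C[C@@]1(C)CC[C@H](C2=CO[C@@]3(CC2)C(=O)O[C@@H]2C[C@@]4(C)CCC[C@H](C)C4=C[C@@H]23)C[C@@H]1C(=C)C | target

## Step count and risks

Total step count: 20. Longest linear sequence: 13 (steps 1–11, 19, 20).

Steps most likely to fail:

1. Step 8. What may go wrong: poor facial selectivity in the ring closure (the cis-fused cyclobutanone forming on the face away from the C10 methyl), or addition of the keteniminium across the C5=C6 bond. Fallback: ring B is closed last by metathesis and the [2+2] is run between two molecules. It sets out from enol triflate 13. Reduction of the C–O bond (Pd(OAc)2, PPh3, HCO2H, Et3N) should give the exocyclic methylene amide F1. Its keteniminium (Tf2O, collidine) is added to buta-1,3-diene in an intermolecular [2+2] with the same regiochemistry, the face now set by the auxiliary alone (of the appropriate hand for F2); hydrolysis should give the cis vinylcyclobutanone F2. Baeyer–Villiger oxidation (H2O2, AcOH) gives the vinyl lactone F3. Ring-closing metathesis with second-generation Grubbs catalyst between the vinyl group and the exocyclic methylene forms C5=C6 and comes back to the route at lactone 18.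

2. Step 19. What may go wrong: slow cross-cycloaddition with competing self-dimerisation or polymerisation of the enal. Fallback: the dihydropyran is built stepwise by radical conjugate addition, hydroxylation and cyclodehydration. It sets out from enal 35. NaI/Me3SiCl in MeCN, then ethane-1,2-diol, should give the iodo bis-dioxolane F4. Radical conjugate addition of F4 to alantolactone 22 (Bu3SnH, AIBN, PhH, 80 °C) joins C13 to the future pyran CH2 and gives lactone F5. Enolate hydroxylation at C11 from the convex face (KN(SiMe3)2, then 2-(phenylsulfonyl)-3-phenyloxaziridine) gives the hydroxy lactone F6. TsOH in wet acetone, then in toluene at reflux, removes both dioxolanes, closes the lactol and dehydrates it, coming back to the route at adduct 36.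

3. Step 5. What may go wrong: migration of the alkyl instead of the alkenyl carbon, or further oxidation of the electron-rich enol lactone. Fallback: the enone CH carbon is cut out and ring B is built by metathesis. It sets out from octalone 9. Ozonolysis with oxidative work-up (O3, then H2O2) should give the keto acid F7. (COCl)2 and then amine 11 give the keto amide F8. Methylenation under non-basic conditions (Zn, CH2Br2, TiCl4) gives the methylene amide F1, which is taken on as in the first fallback (F2, F3) and comes back to the route at lactone 18.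

Further compounds
F1 | step 8 | 3-[(1R,3S)-1,3-dimethyl-2-methylidenecyclohexyl]-1-(trans-2,5-dimethylpyrrolidin-1-yl)propan-1-one | C=C1[C@@H](C)CCC[C@]1(C)CCC(=O)N1C(C)CCC1C
F2 | step 8 | (2R,3S)-2-{[(1R,3S)-1,3-dimethyl-2-methylidenecyclohexyl]methyl}-3-ethenylcyclobutan-1-one | C=C[C@@H]1CC(=O)[C@@H]1C[C@@]1(C)CCC[C@H](C)C1=C
F3 | step 8 | (4S,5R)-5-{[(1R,3S)-1,3-dimethyl-2-methylidenecyclohexyl]methyl}-4-ethenyloxolan-2-one | C=C[C@@H]1CC(=O)O[C@@H]1C[C@@]1(C)CCC[C@H](C)C1=C
F4 | step 19 | iodo bis-dioxolane from 35 (HI adduct, aldehyde and ketone both as 1,3-dioxolanes; side-chain centre as a mixture) | C=C[C@@]1(C)CC[C@H](C(CI)C2OCCO2)C[C@@H]1C1(C)OCCO1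
F5 | step 19 | conjugate adduct of F4 with alantolactone (C11 epimers) | C=C[C@@]1(C)CC[C@H](C(CCC2C(=O)O[C@@H]3C[C@@]4(C)CCC[C@H](C)C4=C[C@@H]32)C2OCCO2)C[C@@H]1C1(C)OCCO1
F6 | step 19 | C11-hydroxy lactone from F5 | C=C[C@@]1(C)CC[C@H](C(CC[C@]2(O)C(=O)O[C@@H]3C[C@@]4(C)CCC[C@H](C)C4=C[C@@H]32)C2OCCO2)C[C@@H]1C1(C)OCCO1
F7 | step 5 | 3-[(1R,3S)-1,3-dimethyl-2-oxocyclohexyl]propanoic acid | OC(=O)CC[C@@]1(C)CCC[C@H](C)C1=O
F8 | step 5 | 3-[(1R,3S)-1,3-dimethyl-2-oxocyclohexyl]-1-(trans-2,5-dimethylpyrrolidin-1-yl)propan-1-one | O=C(CC[C@@]1(C)CCC[C@H](C)C1=O)N1C(C)CCC1C
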